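In a one-step world substrate meets catalyst and becomes target, and one rate constant times the time on offer tells you how far a vessel gets, so the question is how much of that world the earlier runs support.

| setting | theta | alpha | epsilon | Tuesday's | Saturday's | Thursday's | Friday's |
|---|---|---|---|---|---|---|---|
| substrate | 10 mM | 10 mM | 10 mM | 10 mM | 10 mM | 10 mM | 10 mM (fed, over 2.00 min) |
| reagent | 9.5 mM | 4.8 mM | 7.1 mM | 9.50 mM (fed, over 2.00 min) | 9.50 mM | 9.50 mM | 9.50 mM |
| free catalyst | 82 µM | 82 µM | 82 µM | 82 µM | 82 µM | 82 µM | 82 µM |
| remark | run made earlier | run made earlier | run made earlier | a stirred flask in which reagent is dosed at a steady rate over 2.00 min without added volume, worked up at 2.0 min | a single well-mixed tank run continuously and read at steady state, 2.0 min in it on average | a closed flask charged with all of it at once and left for 2.0 min | a stirred flask in which substrate is dosed at a steady rate over 2.00 min without added volume, worked up at 2.0 min |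
| time |  |  |  | 2.0 min |  | 2.0 min | 2.0 min |

| run | time / s | target / % | substrate / % |
|---|---|---|---|
| theta | 10.0 | 7.4 | 91.4 |
| theta | 15.0 | 15.3 | 85.2 |
| theta | 20.0 | 18.5 | 82.6 |
| theta | 30.0 | 25.7 | 74.1 |
| theta | 50.0 | 37.6 | 60.8 |
| theta | 80.0 | 52.1 | 48.7 |
| theta | 120 | 67.7 | 31.3 |
| alpha | 10.0 | 7.3 | 89.1 |
| alpha | 12.0 | 12.6 | 89.1 |
| alpha | 20.0 | 19.5 | 82.2 |
| alpha | 30.0 | 25.7 | 76.1 |
| alpha | 50.0 | 37.3 | 63.5 |
| alpha | 80.0 | 49.3 | 51.0 |
| epsilon | 10.0 | 9.7 | 90.5 |
| epsilon | 12.0 | 11.0 | 88.5 |
| epsilon | 20.0 | 17.4 | 81.1 |
| epsilon | 30.0 | 24.7 | 73.0 |
| epsilon | 50.0 | 38.4 | 60.9 |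
| epsilon | 80.0 | 52.3 | 47.3 |

(scatter of a reading: 1 percentage point)

- the stated concentrations are those of everything mixed, before any reaction; amounts are the same in each set-up
- the feed brings no volume worth counting
- the earlier runs were made in a closed, stirred flask

- the set-up with the highest amount of target at the outlet or at the end, in percent of the substrate put in ("none" if the first two lie within 2 percentage points) (Tuesday's / Saturday's / Thursday's / Friday's / none)
- amount of target at the outlet or at the end, in percent of the substrate put in, Tuesday's
- amount of target at the outlet or at the end, in percent of the substrate put in, Saturday's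
- amount of target at the outlet or at the end, in percent of the substrate put in, Thursday's
- amount of target at the outlet or at the end, in percent of the substrate put in, Friday's

Reagent hardly shows in the rate: at 50.0 s the theta run holds 60.8% of its substrate and the alpha run, with half the reagent, 63.5%. You therefore write the rate as k·c(substrate), pseudo-first-order, though every run began at 10 mM, so that order is assumed rather than shown. This integrates in closed form and folds into Da, the Damköhler number, the count of e-foldings of substrate that the time on offer allows, here 1.16 from the last theta reading. Thursday's closed flask then gives one minus exp(−Da), 68.7%; Saturday's tank gives Da/(one plus Da), 53.7%; and Friday's, where a steady feed term enters the same equation, gives one minus (one minus exp(−Da))/Da, 40.9%.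

Is one number enough? Not for Tuesday's, because Da supposes reagent stands ready, whereas there the feed starts at 0.818 of the substrate's demand, below one. Reagent is thus the limiting reagent at the opening of Tuesday's flask, and you would place it under Thursday's by an amount Da can't give.

The forecast gave 68% for Thursday's, 67% for Tuesday's, 53.5% for Saturday's and 41% for Friday's, and it parts from you on the ranking: “Tuesday and Thursday lie within 2 points, so best is none.”

The flasks give 67.3% for Thursday's, 61.9% for Tuesday's, 52.1% for Saturday's and 45.4% for Friday's, so the best is Thursday's, ahead by 5.4 percentage points, more than the margin of 2 points.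

    substrate + free catalyst ⇌ catalyst intermediate A (K = 554 M⁻¹, k = 254 M⁻¹ s⁻¹)
    reagent + catalyst intermediate A → catalyst intermediate B (k = 6890 M⁻¹ s⁻¹)
    catalyst intermediate B ⇌ free catalyst + target (K = 0.00720 M, k = 2.56 s⁻¹)
    reagent → decomposition product (k = 2.73 × 10⁻⁵ s⁻¹)

In Friday's at 1.22 min, catalyst intermediate A has a half-life against reagent of 0.014 s, far shorter than the 0.72 s of free catalyst against substrate by the forward step alone, and at 2.00 min that flask holds 1.83% of its catalyst as catalyst intermediate A, 52.7% as catalyst intermediate B and 45.5% as free catalyst. Friday's ends 4.5 points above the 40.9% from Da, and the same flask with 2.5 mM of substrate, where Da as read holds that same 40.9%, gives 56.6%.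

Readings and results are calculated on assumed constants; noise was put on by code.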